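**Retrosynthetic overview**
1. The quinone comes from a late aerobic para-oxidation of the ring-C phenol in an 18-membered bis(bibenzyl) macrocycle (last step).
2. The macrocycle is the only ring made in the route. It comes from an intramolecular Pd C–O coupling of the ring-D aryl chloride with either of the two equivalent OH groups of a 2-alkylresorcinol (ring C).
3. Both CH2CH2 bridges come from vinylboron ate complexes by a Pd-induced 1,2-shift of an aryl group from boron to carbon, followed by loss of boron. This is the key step. Bridge B–D is made first, bridge A–C second.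
4. The ring A–O–ring B ether comes from catechol and 1-bromo-4-iodobenzene, followed by para-iodination. The reactivity order C–I > C–Br > C–Cl sets the order of the later C–X events.
5. Rings A–D are bought as simple benzenes, and both C2 units come from vinylmagnesium bromide.

Assumption: the SMILES has no stereocentre or stereo double bond and the ring is taken to give no stable atropisomers, so the target is treated as achiral and needs no stereocontrol.

**Step 1**
Reactants: 1 catechol; 2 1-bromo-4-iodobenzene
Product: 3 2-(4-bromophenoxy)phenol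
Conditions: 1 (3 equiv), CuI (10 mol %), picolinic acid (20 mol %), K3PO4, DMSO, 85 °C, Ar
Reagents that add atoms: none
Why: This is an Ullmann-type Cu-catalysed O-arylation in which C–I reacts far faster than C–Br, and the excess of catechol under argon keeps it at mono-arylation.

**Step 2**
Reactants: 3 2-(4-bromophenoxy)phenol
Product: 4 2-(4-bromophenoxy)-4-iodophenol
Conditions: NIS (1.0 equiv), p-TsOH·H2O (10 mol %), MeCN, 0 °C → rt
Reagents that add atoms: N-iodosuccinimide, O=C1CCC(=O)N1I
Why: This is an electrophilic aromatic iodination in which the free OH is the strongest director and sends iodine para to itself (as with 2-alkoxyphenols), while the brominated ring A is much less activated.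

**Step 3**
Reactants: 5 vinylmagnesium bromide
Product: 6 vinylboronic acid pinacol ester (4,4,5,5-tetramethyl-2-vinyl-1,3,2-dioxaborolane)
Conditions: i-PrOBpin (1.0 equiv), THF, −78 °C → rt; HCl (1 equiv, Et2O); distil
Reagents that add atoms: 2-isopropoxy-4,4,5,5-tetramethyl-1,3,2-dioxaborolane, CC(C)OB1OC(C)(C)C(C)(C)O1
Why: This is a Grignard borylation, in which the vinyl Grignard adds to boron and isopropoxide is lost, the standard route to this boronic ester.

**Step 4**
Reactants: 7 1-chloro-3-iodobenzene; 6 vinylboronic acid pinacol ester; 4 2-(4-bromophenoxy)-4-iodophenol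
Product: 12 2-(4-bromophenoxy)-4-[2-(3-chlorophenyl)ethyl]phenol, via 3-chlorophenyllithium 8 (not isolated), via lithium (3-chlorophenyl)(vinyl)(pinacolato)borate 9 (not isolated), via [2-(4-bromophenoxy)-4-iodophenoxy]trimethylsilane 10 (not isolated), via racemic benzylic boronate 11 (not isolated)
Conditions: (a) 7, t-BuLi (2.0 equiv), Et2O, −78 °C; 6, → rt; swap to THF; (b) 4, HMDS (0.6 equiv), cat. (NH4)2SO4, THF, 65 °C, evaporate; (c) a + b, Pd(OAc)2 (3 mol %), dcypf (3.6 mol %), KOTf (2.2 equiv), THF, 60 °C; (d) TBAF·3H2O (4 equiv), 65 °C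
Reagents that add atoms: tert-butyllithium, [Li]C(C)(C)C (Li is present only in 8 and 9); hexamethyldisilazane, C[Si](C)(C)N[Si](C)(C)C (Me3Si is present only in 10 and 11 and is gone in 12)
Why: This is a Pd-catalysed conjunctive cross-coupling in which the cationic aryl-Pd(II) formed from the C–I bond of 10 (C–Br and C–Cl stay) binds the vinyl group of 9 and sets off the 1,2-shift of the 3-chlorophenyl group from boron to carbon (1,2-metallate rearrangement), reductive elimination gives 11, and the known fluoride-mediated protodeboronation of this benzylic boronate removes boron, Me3Si and the racemic stereocentre in the same pot.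

**Step 5**
Reactants: 13 resorcinol
Product: 14 2-iodoresorcinol
Conditions: I2 (1.05 equiv), NaHCO3 (1.1 equiv), H2O, 0 °C → rt
Reagents that add atoms: iodine, II
Why: This is an electrophilic iodination of the resorcinolate in water, which is known to give the 2-iodo isomer (carbon between the two oxygens) selectively.

**Step 6**
Reactants: 12 2-(4-bromophenoxy)-4-[2-(3-chlorophenyl)ethyl]phenol; 6 vinylboronic acid pinacol ester; 14 2-iodoresorcinol
Product: 21 2-{2-[4-(5-[2-(3-chlorophenyl)ethyl]-2-hydroxyphenoxy)phenyl]ethyl}resorcinol, via sodium phenoxide 15 (not isolated), via TBS ether 16 (not isolated), via ring-A aryllithium 17 (not isolated), via lithium aryl(vinyl)(pinacolato)borate 18 (not isolated), via 2-iodoresorcinol bis(trimethylsilyl) ether 19 (not isolated), via tris-silylated benzylic boronate 20 (not isolated)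
Conditions: (a) 12, NaH (1.0 equiv), THF, 0 °C; TBSCl (1.0 equiv), rt; t-BuLi (2.0 equiv), −78 °C; 6, → rt; (b) 14, HMDS (1.2 equiv), cat. (NH4)2SO4, THF, 65 °C, evaporate; (c) a + b, Pd(OAc)2 (5 mol %), dcypf (6 mol %), KOTf (2.2 equiv), THF, 65 °C; (d) TBAF·3H2O (8 equiv), 65 °C, Ar
Reagents that add atoms: sodium hydride, [Na+].[H-] (Na is present in 15 only); tert-butyldimethylsilyl chloride, CC(C)(C)[Si](C)(C)Cl (present in 16–18 and 20 only); tert-butyllithium, [Li]C(C)(C)C (Li is present in 17 and 18 only); hexamethyldisilazane, C[Si](C)(C)N[Si](C)(C)C (present in 19 and 20 only)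
Why: Proposed new method: a traceless conjunctive cross-coupling on a 2,6-dioxygenated aryl iodide, in which oxidative addition of Pd(0)/dcypf into the hindered C–I bond of 19 and removal of iodide by K+ give a cationic aryl-Pd(II) that binds the vinyl group of borate 18, this triggers the anti 1,2-shift of ring A from boron to the α-carbon while Pd takes the β-carbon (1,2-metallate rearrangement), the crowded aryl group speeds C(sp3)–C(sp2) reductive elimination to 20 ahead of β-hydride loss, and fluoride then strips all three silyl groups so that a freed ortho-phenoxide closes on boron to a six-membered borate whose weakened benzylic C–B bond is protonated by water (which also erases the racemic stereocentre); the closest known reaction types are the Pd-catalysed conjunctive cross-coupling of vinylboron ate complexes with unhindered aryl halides or triflates and the fluoride-mediated protodeboronation of benzylic boronic esters.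

**Step 7**
Reactants: 21 2-{2-[4-(5-[2-(3-chlorophenyl)ethyl]-2-hydroxyphenoxy)phenyl]ethyl}resorcinol
Product: 22 18-membered macrocyclic bis-phenol (ring C is a 3-aryloxy-2-alkylphenol with H para to its OH; ring B keeps its OH)
Conditions: Pd(OAc)2 (10 mol %), t-BuXPhos (15 mol %), K3PO4 (4 equiv), toluene/1,4-dioxane, 100 °C, 2 mM, slow addition, Ar
Reagents that add atoms: none
Why: This is an intramolecular Buchwald-type Pd-catalysed diaryl ether synthesis from an unactivated aryl chloride and an ortho-alkylphenol, in which the two resorcinol OH groups are equivalent so either gives 22, while the ring-B OH could only close a strained 10-membered cyclophane.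

**Step 8**
Reactants: 22 macrocyclic bis-phenol
Product: 23 marchantinquinone
Conditions: Co(salen) (15 mol %), O2 (1 atm), DMF, rt
Reagents that add atoms: dioxygen, O=O
Why: This is a Co(salen)/O2 oxidation of a phenol to a p-quinone, which works well on resorcinol mono-ethers with a free para C–H (ring C), whereas the ring-B phenol is para-blocked by the alkyl bridge and belongs to the sluggish 2-alkoxy-4-alkylphenol class with no path to a quinone.

**Compound list**
1 | catechol | Oc1ccccc1O | starting material
2 | 1-bromo-4-iodobenzene | Brc1ccc(I)cc1 | starting material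
3 | 2-(4-bromophenoxy)phenol | Oc1ccccc1Oc1ccc(Br)cc1 | intermediate
4 | 2-(4-bromophenoxy)-4-iodophenol | Oc1ccc(I)cc1Oc1ccc(Br)cc1 | intermediate
5 | vinylmagnesium bromide | C=C[Mg]Br | starting material
6 | vinylboronic acid pinacol ester | C=CB1OC(C)(C)C(C)(C)O1 | intermediate
7 | 1-chloro-3-iodobenzene | Clc1cccc(I)c1 | starting material
8 | 3-chlorophenyllithium | [Li]c1cccc(Cl)c1 | intermediate
9 | lithium (3-chlorophenyl)(vinyl)(pinacolato)borate | [Li+].C=C[B-]1(c2cccc(Cl)c2)OC(C)(C)C(C)(C)O1 | intermediate
10 | [2-(4-bromophenoxy)-4-iodophenoxy]trimethylsilane | C[Si](C)(C)Oc1ccc(I)cc1Oc1ccc(Br)cc1 | intermediate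
11 | racemic {2-(4-bromophenoxy)-4-[2-(3-chlorophenyl)-2-(pinacolatoboryl)ethyl]phenoxy}trimethylsilane (B–D benzylic boronate) | C[Si](C)(C)Oc1ccc(CC(B2OC(C)(C)C(C)(C)O2)c2cccc(Cl)c2)cc1Oc1ccc(Br)cc1 | intermediate
12 | 2-(4-bromophenoxy)-4-[2-(3-chlorophenyl)ethyl]phenol | Oc1ccc(CCc2cccc(Cl)c2)cc1Oc1ccc(Br)cc1 | intermediate
13 | resorcinol | Oc1cccc(O)c1 | starting material
14 | 2-iodoresorcinol | Oc1cccc(O)c1I | intermediate
15 | sodium 2-(4-bromophenoxy)-4-[2-(3-chlorophenyl)ethyl]phenoxide (sodium phenoxide of 12) | [Na+].[O-]c1ccc(CCc2cccc(Cl)c2)cc1Oc1ccc(Br)cc1 | intermediate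
16 | tert-butyl{2-(4-bromophenoxy)-4-[2-(3-chlorophenyl)ethyl]phenoxy}dimethylsilane (TBS ether of 12) | CC(C)(C)[Si](C)(C)Oc1ccc(CCc2cccc(Cl)c2)cc1Oc1ccc(Br)cc1 | intermediate
17 | tert-butyl{4-[2-(3-chlorophenyl)ethyl]-2-(4-lithiophenoxy)phenoxy}dimethylsilane (ring-A aryllithium, Li in place of Br of 16) | CC(C)(C)[Si](C)(C)Oc1ccc(CCc2cccc(Cl)c2)cc1Oc1ccc([Li])cc1 | intermediate
18 | lithium aryl(vinyl)(pinacolato)borate in which the aryl group on boron is ring A of 17 | [Li+].C=C[B-]1(c2ccc(Oc3cc(CCc4cccc(Cl)c4)ccc3O[Si](C)(C)C(C)(C)C)cc2)OC(C)(C)C(C)(C)O1 | intermediate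
19 | 2-iodoresorcinol bis(trimethylsilyl) ether | C[Si](C)(C)Oc1cccc(O[Si](C)(C)C)c1I | intermediate
20 | racemic A–C benzylic pinacol boronate, ring C–CH2–CH(Bpin)–ring A, with two OTMS groups on ring C and the OTBS group on ring B | C[Si](C)(C)Oc1cccc(O[Si](C)(C)C)c1CC(B1OC(C)(C)C(C)(C)O1)c1ccc(Oc2cc(CCc3cccc(Cl)c3)ccc2O[Si](C)(C)C(C)(C)C)cc1 | intermediate
21 | seco triol, 2-{2-[4-(5-[2-(3-chlorophenyl)ethyl]-2-hydroxyphenoxy)phenyl]ethyl}resorcinol | Oc1cccc(O)c1CCc1ccc(Oc2cc(CCc3cccc(Cl)c3)ccc2O)cc1 | intermediate
22 | 18-membered macrocyclic bis-phenol | Oc1cccc2c1CCc1ccc(cc1)Oc1cc(ccc1O)CCc1cccc(c1)O2 | intermediate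
23 | marchantinquinone | O=C1C=CC(=O)C2=C1CCc1ccc(cc1)Oc1cc(ccc1O)CCc1cccc(c1)O2 | target

**Totals:** 8 steps. The longest linear sequence is 6 steps (1, 2, 4, 6, 7, 8). Steps 4 and 6 are telescoped sequences. Each counts as one step because nothing is purified between its operations.

**Steps most likely to fail**

Step 6 (the proposed new step). The hindered, electron-rich iodide 19 may add to Pd too slowly. The ate complex may give direct aryl or vinyl transfer instead of the 1,2-shift. The cyclic borate formed after desilylation may also resist protonolysis. The fallback sets out from 12 and comes back to the route at 21. It uses known chemistry only and costs one more step. Suzuki–Miyaura vinylation of the C–Br bond of 12 with 6 (Pd(dppf)Cl2, K2CO3, dioxane/H2O, 80 °C; C–Cl stays) gives 4-[2-(3-chlorophenyl)ethyl]-2-(4-vinylphenoxy)phenol F1. Anti-Markovnikov hydroboration with 9-BBN-H (2.2 equiv, THF) then gives the B-alkyl-9-borabicyclononane F2, whose phenol is borinated in passing and freed again by aqueous base. Without isolation, it is coupled with unprotected 14 in a B-alkyl Suzuki–Miyaura reaction (Pd(dppf)Cl2, aq K3PO4, THF/DMF, 60 °C) to give 21.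

Step 7. At 2 mM the Pd C–O coupling of an aryl chloride may stall or give oligomers. The fallback sets out from 21 and comes back to the route at 22. It changes the polarity of ring D. Pd-catalysed borylation of the aryl chloride with B2(OH)4 (XPhos-Pd precatalyst, KOAc, EtOH, 80 °C) gives the seco arylboronic acid F3. This is closed by an oxidative intramolecular Chan–Evans–Lam etherification (Cu(OAc)2, pyridine, 4 Å MS, CH2Cl2, air, 1 mM) to give 22.

Step 8. The free ring-B phenol may be attacked, or ring C may react slowly. The fallback sets out from 22 and comes back to the route at 23. It replaces the radical oxidation by a para-selective electrophilic substitution, which picks the doubly activated ring-C position. Azo coupling with 4-sulfobenzenediazonium (1 equiv, aq Na2CO3/THF, 0 °C) gives the ring-C para-azo dye F4. Na2S2O4 cleaves it to the macrocyclic p-aminophenol F5. FeCl3 in dilute HCl then oxidises only this aminophenol, through the quinone imine and its hydrolysis, to 23.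

**Further compounds**
F1 | step 6 | 4-[2-(3-chlorophenyl)ethyl]-2-(4-vinylphenoxy)phenol | Oc1ccc(CCc2cccc(Cl)c2)cc1Oc1ccc(C=C)cc1
F2 | step 6 | B-alkyl-9-borabicyclononane from F1 | Oc1ccc(CCc2cccc(Cl)c2)cc1Oc1ccc(CCB2C3CCCC2CCC3)cc1
F3 | step 7 | seco arylboronic acid (Cl of 21 replaced by B(OH)2) | OB(O)c1cccc(CCc2ccc(O)c(Oc3ccc(CCc4c(O)cccc4O)cc3)c2)c1
F4 | step 8 | ring-C para-azo dye of 22 with a 4-sulfophenyl group | Oc1ccc(/N=N/c3ccc(cc3)S(=O)(=O)O)c2c1CCc1ccc(cc1)Oc1cc(ccc1O)CCc1cccc(c1)O2
F5 | step 8 | macrocyclic p-aminophenol (NH2 para to the ring-C OH) | Oc1ccc(N)c2c1CCc1ccc(cc1)Oc1cc(ccc1O)CCc1cccc(c1)O2
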